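**Early times.** In the first minutes of the autumn run, solid substrate dissolves into starting material, which closes to ring or pairs to open dimer. The ring readings peak at 37.0 % at 20.0 min, where the solid substrate reading is 0.6 %, with a scatter of 0.5 percentage points.

| flask | solid substrate | temperature | remark | time |
|---|---|---|---|---|
| autumn | 0.83 M | 25 °C | the very flask that is asked about, followed so far |  |
| summer | 0.56 M | 10 °C | run made earlier |  |
| flask | 0.83 M | 25 °C |  | 1.5 h |

| run | time / min | ring / % | solid substrate / % |
|---|---|---|---|
| autumn | 10.0 | 30.7 | 10.5 |
| autumn | 20.0 | 37.0 | 0.6 |
| autumn | 30.0 | 33.4 | 0 |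
| autumn | 40.0 | 29.7 | 0 |
| autumn | 50.0 | 28.2 | 0 |
| summer | 6.00 | 7.0 | 12.4 |
| summer | 15.0 | 16.7 | 0 |
| summer | 30.0 | 20.7 | 0.1 |
| summer | 50.0 | 18.7 | 0 |
| summer | 80.0 | 17.2 | 0.6 |

(readings scatter by 0.5 percentage points)

- Thursday's: change nothing and wait 1.5 h more
- Saturday's: at 1.5 h raise the temperature by 20 K, then wait 1.5 h
- Friday's: at 1.5 h take out 90 % of the ring then present, then wait 1.5 h

- percentages count the solid substrate that a species holds: one open dimer counts as two
- solid, in amounts per volume of the solution: solid substrate
- ring taken out counts as made
- candidate steps: solid substrate <-> starting material; starting material <-> ring; 2 starting material <-> open dimer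
- at the start none of the solid substrate is in solution

- ring, in percent of the solid substrate first charged, at 1.5 h
- the option that brings most further ring ("none" if no option brings more than 2 percentage points) (Thursday's / Saturday's / Friday's / none)
- ring present, with what was taken out counted in, in percent of the solid substrate first charged, after Saturday's
- ring present, with what was taken out counted in, in percent of the solid substrate first charged, after Friday's

**The crossing.** I read that peak as the handover from kinetic to thermodynamic control. Ring then falls to 28.2 %, and the last two drops shrink by a factor 0.405. Summing that series, I put ring at 27.2 % at 1.5 h, so Thursday's brings no gain in my reckoning.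

**Raw lift.** Ring odds, ring over the rest of the charge, read 0.393 at the autumn run's last reading and 0.208 at the summer run's, 15.0 K colder. Their quotient is 1.89. Stretched over 20 K, it takes my odds of 0.373 to a ring of 46.6 % after Saturday's.

**Weak link.** The autumn run had 1.48 times the summer charge, and this is a ring–chain balance: open dimer takes two starting material. If both balance against starting material, ring goes as starting material and open dimer as its square, so where open dimer dominates, ring's share falls as the root of the charge, and I multiply the odds by that root. This gives 2.30, the heat lift, the factor on ring odds over those 15.0 K at equal charge. I commit to 53.1 % after Saturday's.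

**The forecast.** It gives 25 % at 1.5 h, 35 % after Saturday's and 40 % after Friday's, and it picks Friday's. It agrees that “heat favours ring over dimer”, but my Saturday figure stands higher than its Friday figure, so I pick Saturday's.

**The flask.** The flask holds 22.7 % ring at 1.5 h. Saturday's wins with 55.9 %, against 35.5 % after Friday's, and Thursday's changes ring by −3.6 points.

    solid substrate ⇌ starting material, rate k1*(cs1 - [starting material]) while solid is left; crystals form when [starting material] > cs1 (solubility = 0.540 M, k = 0.325 min⁻¹)
    starting material ⇌ ring (K = 0.800, k = 0.164 min⁻¹, Ea = 78.0 kJ mol⁻¹, ΔH = 48.0 kJ mol⁻¹)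
    2 starting material ⇌ open dimer (K = 6.90 M⁻¹, k = 0.0312 M⁻¹ min⁻¹, Ea = 74.0 kJ mol⁻¹, ΔH = −29.0 kJ mol⁻¹)
    (constants at 25 °C)

**Closure against dimer.** At 90.0 min in the flask, closure to ring has a forward half-life of 4.2 min, shorter than the 20.7 min relaxation half-life of the dimer step. Ring over starting material stands at 0.831 at 45.0 min and 0.815 at 90.0 min, while open dimer grows from 36.0 % to 49.4 %. Starting from the flask's 22.7 %, the heat lift gives 47.1 % for Saturday's, against 55.9 %. For the repeat at 50 °C it gives 54.1 %, against a simulated 65.9 %.

All runs stem from a simulated flask on assumed constants, and the scatter is random.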